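At early times, if both products arise by capture of one common species, their ratio should show how the two nucleophiles compete. The zero of the scale is then the case of equal molecules: with 2.00 equiv of first nucleophile against 1.50 equiv of second, target would take 57.1 % of the two products.

| flask | substrate | first nucleophile | second nucleophile | remark | time |
|---|---|---|---|---|---|
| eta | 0.50 M | 2 equiv | 1.5 equiv | the very flask that is asked about, followed so far |  |
| alpha | 1 M | 2 equiv | 1.5 equiv | run made earlier |  |
| flask | 0.50 M | 2.00 equiv | 1.50 equiv |  | 3.0 d |

| run | time / h | target / % | other capture product / % |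
|---|---|---|---|
| eta | 5.00 | 5.4 | 3.2 |
| eta | 10.0 | 9.7 | 10.9 |
| eta | 15.0 | 13.0 | 14.4 |
| eta | 20.0 | 14.1 | 20.2 |
| eta | 25.0 | 19.2 | 21.5 |
| eta | 30.0 | 21.6 | 24.5 |
| eta | 40.0 | 20.0 | 26.8 |
| alpha | 1.50 | 0 | 0.8 |
| alpha | 4.00 | 6.1 | 6.4 |
| alpha | 8.00 | 8.9 | 9.5 |
| alpha | 12.0 | 10.1 | 12.1 |
| alpha | 20.0 | 14.3 | 20.9 |
| alpha | 25.0 | 15.0 | 22.9 |
| alpha | 30.0 | 15.3 | 25.7 |

(scatter of a reading: 1 percentage point)

- share of target in target plus other capture product at 2.0 h
- share of target in target plus other capture product at 12 h
- share of target in target plus other capture product at 3.0 d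

- the analysis behind the earlier runs scatters by 1 percentage point, standard deviation

Two ways read the departure from that zero. The eta run up to 15.0 h gives a target share of 49.6 %, and the alpha run from 4.00 h to 12.0 h gives 47.3 %. Both stand lower than the zero, but their gap of 2.3 percentage points, with each reading scattering by 1 point, is not resolved by so few readings. Later they part: the eta run reads 42.7 % at 40.0 h, while the alpha run reads less, 37.3 %, already at 30.0 h. So the more concentrated run cheats more, and target seems to be lost with concentration. If the shortfall scales with concentration, the share at vanishing concentration is about 52.0 %, a reading uncertain by several points. Per molecule, the first nucleophile is then worth 0.813 of the second. This is the selectivity factor, target made per other capture product divided by the ratio of the two nucleophile amounts. For the eta flask at 2.0 h this reckoning gives 52.0 %.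

The forecast gives 50 %, 47 % and 36 %, reading the drift thus: “target is probably being converted to other product by a concentration-dependent step”.

The flask gives 53.7 %, 49.5 % and 43.1 %.

    substrate + target → side product (k = 3.00 × 10⁻⁵ /M/s)
    intermediate → decomposed reagent (k = 5.30 × 10⁻⁷ /s)
    intermediate → solvolysis product (k = 2.60 × 10⁻⁵ /s)
    substrate → intermediate (k = 1.10 × 10⁻⁵ /s)
    first nucleophile + intermediate → target (k = 7.50 × 10⁻⁵ /M/s)
    second nucleophile + intermediate → other capture product (k = 8.30 × 10⁻⁵ /M/s)

At 3.00 d the eta flask holds 81 % and 80 % of the two nucleophile charges, so the factor gives a capture ratio of 1.10, and the flask's ratio stands at 1.2. Target, meanwhile, is made 2.67 times faster than used up at 0.575 d, but 1.57 times at 3.00 d, with side product reaching 28.3 %, each molecule counted as two.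

In the neighbour flask with 0.800 equiv of first nucleophile, the factor gives an early share of 30.2 %. That flask gives 31.7 % at 2.0 h and 23.0 % at 3.0 d.

Readings and results are simulated for an exercise; noise was put on by code.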